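## The problem

Target 16 is (2S)-2-(3,4-dimethoxyphenyl)-5,7,8-trimethoxy-2,3-dihydro-4H-chromen-4-one. It is a flavanone in which benzo ring A (C4a to C8a) is fused to the dihydropyranone ring C, and ring B, a 3,4-dimethoxyphenyl group, sits on C2.

- **Stereocentre.** C2 is the only one. It is benzylic and β to the C4 ketone, and nothing else in the molecule can direct it, so a catalyst must set it.
- **Lability.** The β-aryloxy ketone reopens to the 2'-hydroxychalcone by E1cB elimination under base. C2 is therefore best created last and kept away from base afterwards.
- **Ring A pattern.** Oxygen sits on C5, C7, C8 and C8a; only C6 carries hydrogen. The two oxygens flanking the acyl-bearing C4a (at C5 and C8a) are nearly alike, yet one must become O1 and the other a methyl ether. Confusing them gives the 5,6,7-trimethoxy isomer.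
- **Sensitive groups.** The peri 5-methoxy group is cleaved by Lewis acids that chelate the C4 carbonyl. The enone of any chalcone precursor is a Michael acceptor. A pyrone precursor is opened by alkoxide.
- **Enabling feature.** C4a carries the acyl group between two oxygenated carbons (C5, C8a), with a further oxygen meta at C7. This is an acylphloroglucinol, the ring a polyketide chain gives when its doubly activated methylene (C4a) closes on a terminal ester carbon (C8a). The C8 oxygen can travel as an enol ether methoxy group of a 2-pyrone that masks the chain.

## Retrosynthesis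

**16 to 15 (O1–C2).** Cutting O1–C2 by a retro-oxa-Michael step gives the 2'-hydroxychalcone 15, an achiral isomer of the target. The neighbouring cut at C2–aryl would need a chromone and an aryl metal reagent and would not suit an open-chain precursor. The forward step must control the face of phenoxide attack on the enone β-carbon and stop before retro-Michael equilibration.

**15 to 13 to 12 (two O–methyl bonds).** Chalcone 15 has a free 2'-hydroxyl next to the 3'-methoxy group and a methyl ether at C6'. Direct monomethylation of the 2',6'-diphenol 12 at the less hindered oxygen was considered and set aside. Its selectivity is only steric, and 12 closes easily to two regioisomeric 5-hydroxyflavanones under the same basic conditions. Instead, 12 is fully methylated to the hexamethyl ether 13, and the 2'-methoxy group is then removed under chelation control to give 15. This costs one extra step but replaces a kinetic competition by a preference that is well established for 2,3,4,6-tetramethoxyaryl ketones. The permethylation also collects any flavanone formed on the way.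

**12 to 10 (C4a–C8a, the key cut).** Opening ring A between C4a and C8a leads through the open-chain ester 11 back to the 6-(2-oxoalkenyl)-3,4-dimethoxy-2-pyrone 10, an isomer of 12. The neighbouring cut at C4a–C4 (acylation of a preformed tetraoxygenated benzene with a cinnamoyl chloride) needs a strong Lewis acid on an electron-rich arene and an enone, where conjugate arylation competes. The pyrone cut builds ring A with all four oxygens placed by construction and gives the chalcone at the right oxidation level in one isomerisation. The forward reaction must fold 11 in the Claisen mode and spare the styryl ketone.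

**10 to 4 and 7 (CH2–C(=O) bond).** Cutting between the pyrone methylene and the ketone carbonyl gives the 6-methylpyrone 4 and the cinnamoyl Weinreb amide 7. The forward step is acylation of the lithiated pyrone 8 through the adduct 9. It must give 1,2-addition and no double addition.

**4 to 3 to 2 to 1 (C3–O bond).** The 3-methoxy group is traced to methanol and the carbenoid from diazo dione 2, which comes from the commodity lactone 1 by diazo transfer. O-methylation of 3 gives 4. A copper-mediated exchange of a 3-bromopyrone with NaOMe was rejected because hot methoxide is the reagent that opens the pyrone ring in step 6.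

**7 to 5 (amide bond).** Amide 7 comes from 3,4-dimethoxycinnamic acid 5 through the acyl imidazolide 6.

## Roads not taken

**Alternative 1:** The cut runs through ring A at C5–C6, C7–C8 and C8–C8a, with ring C and C2 already in place. The alkenyl(methoxy)carbene complex of zerovalent chromium A2 would be heated with methoxyacetylene A3. Alkyne insertion, CO insertion and electrocyclisation (Dötz benzannulation) would give the 8-hydroxy-5,7-dimethoxyflavan A1.
- Merits: three ring bonds form in one step and every oxygen is placed unambiguously. O1 is already in the ring, so no hydroxyl has to be told from another. In this respect it is better than the chosen plan.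
- Weak points: stoichiometric chromium; a volatile alkoxyalkyne whose insertion regiochemistry is less reliable than that of alkyl alkynes; A2 needs an enantiopure dihydropyran, so the stereocentre is bought early. A1 lacks the C4 carbonyl, and a late benzylic oxidation at C4 must spare C2–H, which is benzylic, α to oxygen and stereogenic.
- Comparison: the chosen plan has the C4 carbonyl from the start, sets C2 last and uses no stoichiometric heavy metal. It pays with steps 7 and 8 for the differentiation that this road gets free.

**Alternative 2:** The cut is at C4a–C4, C4–C3 and O1–C2. Iodophenol A5, aryl alkyne A6 and CO would combine under PdCl2(PPh3)2 (divalent palladium precatalyst) and a secondary amine. Carbonylative Sonogashira coupling and 6-endo closure would give flavone A4, and asymmetric hydrogenation of C2=C3 would follow.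
- Merits: the whole skeleton in one three-component step, and O1 versus the 5-methoxy group fixed by A5. This road is probably shorter and surer in constitution than the chosen one.
- Weak points: A5 is not an article of commerce and needs a regioselective iodination of an electron-rich phenol with two open positions. Closure to the aurone competes. A4 is two hydrogens too high in oxidation level, and hydrogenation of an electron-rich flavone tends to run on to the flavan-4-ol, which must be reoxidised.
- Comparison: the chosen plan reaches the chalcone oxidation level directly, so C2 arises by isomerisation, and it starts from two commodity chemicals. Against the regiochemical security of A5 it has to set steps 7 and 8.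

**Alternative 3:** The key cut is C4a–C5. A lithiated enantiopure dihydropyran would add to the methoxycyclobutenedione A9 to give cyclobutenone A8. On heating, A8 would open to a dienylketene that closes on C4a and enolises (Moore-type ring expansion) to the hydroquinone A7.
- Merits: a neutral thermal key step and every ring A oxygen placed by construction. Both phenols of A7 are simply methylated, so there is no differentiation problem. Here it is superior.
- Weak points: the enantiopure 2-aryl-4-silyloxy-dihydropyran and its lithiation next to oxygen (in competition with the benzylic C2–H) are a multi-step project. Addition to A9 must be regioselective and A7 is air-sensitive. After the key step, double methylation, desilylation and oxidation at C4 are still needed.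
- Comparison: the chosen plan is far shorter, keeps C4 as a ketone throughout and carries no stereocentre through organolithium chemistry. It concedes positional certainty at the two ortho oxygens.

Key step: step 6

Assumption: the quinidine-derived thiourea of step 9 is taken to give the (2S) product; the quinine-derived pseudoenantiomer is equally available and would replace it if the sense proves opposite.

## Route

Step 1
Reactants: 1 4-hydroxy-6-methyl-2H-pyran-2-one
Product: 2 3-diazo-6-methyl-2H-pyran-2,4(3H)-dione
Conditions: 4-acetamidobenzenesulfonyl azide, Et3N, MeCN, 0 °C to rt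
Reagents that add atoms: 4-acetamidobenzenesulfonyl azide, CC(=O)Nc1ccc(cc1)S(=O)(=O)N=[N+]=[N-]
Why: Regitz diazo transfer to a cyclic 1,3-dicarbonyl compound; C3 of 1 is the only doubly activated carbon, and the sulfonamide by-product is removed by filtration and chromatography.

Step 2
Reactants: 2 3-diazo-6-methyl-2H-pyran-2,4(3H)-dione
Product: 3 4-hydroxy-3-methoxy-6-methyl-2H-pyran-2-one
Conditions: Rh2(OAc)4 (1 mol%), MeOH, ClCH2CH2Cl, 70 °C
Reagents that add atoms: methanol, CO
Why: Rhodium carbenoid O–H insertion into methanol, the usual fate of carbenoids from cyclic 2-diazo-1,3-dicarbonyl compounds in alcohols; the 3-methoxy dione enolises to the 4-hydroxy-2-pyrone, and the neutral conditions leave the lactone alone.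

Step 3
Reactants: 3 4-hydroxy-3-methoxy-6-methyl-2H-pyran-2-one
Product: 4 3,4-dimethoxy-6-methyl-2H-pyran-2-one
Conditions: Me2SO4, K2CO3, acetone, reflux
Reagents that add atoms: dimethyl sulfate, COS(=O)(=O)OC
Why: Williamson-type O-methylation of the vinylogous acid; with carbonate in acetone, 4-hydroxy-2-pyrones are alkylated on the C4 oxygen to give the 4-methoxy-2-pyrone and not the 2-methoxy-4-pyrone.

Step 4
Reactants: 5 (2E)-3-(3,4-dimethoxyphenyl)prop-2-enoic acid
Product: 7 (2E)-3-(3,4-dimethoxyphenyl)-N-methoxy-N-methylprop-2-enamide, via acyl imidazolide 6 (not isolated)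
Conditions: 1,1'-carbonyldiimidazole, CH2Cl2, rt; then MeNHOMe·HCl, rt
Reagents that add atoms: N,O-dimethylhydroxylamine hydrochloride, CNOC.Cl
Why: Weinreb amide formation through the acyl imidazolide 6; the imidazole released on activation frees the amine from its salt, and the E-alkene is not touched.

Step 5
Reactants: 4 3,4-dimethoxy-6-methyl-2H-pyran-2-one; 7 (2E)-3-(3,4-dimethoxyphenyl)-N-methoxy-N-methylprop-2-enamide
Product: 10 6-[(3E)-4-(3,4-dimethoxyphenyl)-2-oxobut-3-en-1-yl]-3,4-dimethoxy-2H-pyran-2-one, via lithiated pyrone 8 (not isolated), via lithium hemiaminal adduct 9 (not isolated)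
Conditions: LiN(iPr)2 (1.1 equiv), THF, −78 °C; then 7, −78 to −30 °C; cold 1 M HCl
Reagents that add atoms: none
Why: Kinetic deprotonation of the 6-methyl group gives the vinylogous enolate 8 (C3 is blocked by its methoxy group), which adds to the amide carbonyl of 7 in a Weinreb ketone synthesis; the chelated adduct 9 persists until the acid quench, so the acidic methylene of 10 never meets 8 and no second addition occurs.

Step 6
Reactants: 10 6-[(3E)-4-(3,4-dimethoxyphenyl)-2-oxobut-3-en-1-yl]-3,4-dimethoxy-2H-pyran-2-one
Product: 12 (2E)-1-(2,6-dihydroxy-3,4-dimethoxyphenyl)-3-(3,4-dimethoxyphenyl)prop-2-en-1-one, via open-chain methyl ester 11 (not isolated)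
Conditions: Mg(OMe)2 (5 equiv), MeOH, reflux, N2; then cold 1 M HCl
Reagents that add atoms: none
Why: Methoxide adds to the lactone carbonyl of 10 and the ring opens to the methyl ester 11, held as a magnesium chelate of its 5,7-diketone; the two methoxy-bearing carbons remain a (Z)-enol ether unit that keeps the ester and the chain cis, as they were in the pyrone. The doubly activated C6 methylene of 11 (C4a of the target) then attacks the ester carbonyl (C8a) in a Claisen condensation, a 6-exo-trig closure; loss of the methoxide taken up earlier and enolisation give ring A as the magnesium bis-phenoxide of 12, a sink that drains the reversible ring opening. The closest known reaction type is the Mg(OMe)2-mediated ring transformation of 6-(2-oxoalkyl)-4-methoxy-2-pyrones into 2-acyl-5-methoxyresorcinols, the laboratory counterpart of the chalcone synthase folding. No stereocentre is formed. The step needs Claisen and not aldol folding: the ester α-carbon is an enol ether carbon that can react only through a dienolate, whereas magnesium chelation of the β-diketone activates C6 and holds it near the ester. It also needs the styryl ketone to survive: as part of a chelated diketonate and then of a bis-phenoxide it is a poor acceptor for methoxide. The acidified crude product goes directly into step 7, so slow closure of free 12 to flavanones is of no consequence.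

Step 7
Reactants: 12 (2E)-1-(2,6-dihydroxy-3,4-dimethoxyphenyl)-3-(3,4-dimethoxyphenyl)prop-2-en-1-one
Product: 13 (2E)-3-(3,4-dimethoxyphenyl)-1-(2,3,4,6-tetramethoxyphenyl)prop-2-en-1-one
Conditions: MeI (excess), K2CO3, DMF, 50 °C
Reagents that add atoms: iodomethane, CI
Why: Exhaustive Williamson methylation of both chelated phenols; any 5-hydroxyflavanone formed from 12 by adventitious closure reopens under carbonate (E1cB) and is methylated too, so the chalcone and both flavanone isomers should converge on the single ether 13.

Step 8
Reactants: 13 (2E)-3-(3,4-dimethoxyphenyl)-1-(2,3,4,6-tetramethoxyphenyl)prop-2-en-1-one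
Product: 15 (2E)-3-(3,4-dimethoxyphenyl)-1-(2-hydroxy-3,4,6-trimethoxyphenyl)prop-2-en-1-one, via dichloroboron chelate 14 (not isolated)
Conditions: BCl3 (1.2 equiv), CH2Cl2, −78 to 0 °C; then H2O
Reagents that add atoms: none
Why: Chelation-controlled aryl methyl ether cleavage: BCl3 binds the ketone oxygen and an ortho methoxy oxygen, chloride removes the methyl group, and the six-membered chelate 14 is hydrolysed on work-up. Of the two ortho methoxy groups, the one at C2' is flanked on both sides, twisted out of the ring plane and more basic, which is the preference by which 2,3,4,6-tetramethoxyaryl ketones give their 2-hydroxy-3,4,6-trimethoxy derivatives; once the chelate has formed, the remaining ethers are left alone.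

Step 9
Reactants: 15 (2E)-3-(3,4-dimethoxyphenyl)-1-(2-hydroxy-3,4,6-trimethoxyphenyl)prop-2-en-1-one
Product: 16 (2S)-2-(3,4-dimethoxyphenyl)-5,7,8-trimethoxy-2,3-dihydro-4H-chromen-4-one
Conditions: 1-[3,5-bis(trifluoromethyl)phenyl]-3-[(9R)-6'-methoxycinchonan-9-yl]thiourea (10 mol%), toluene, 0 °C to rt; recrystallisation
Reagents that add atoms: none
Why: Catalytic enantioselective intramolecular oxa-Michael addition (6-endo-trig): the quinuclidine nitrogen deprotonates the 2'-hydroxyl while the thiourea binds the enone carbonyl, so the phenoxide attacks one face of the β-carbon and C2 is set by the catalyst alone. The 6'-methoxy group twists the aryl ketone and favours the closed form; the catalyst is removed once conversion stops so that retro-Michael opening cannot erode the enantiomeric purity, which recrystallisation then completes.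

## Compound list

1 | 4-hydroxy-6-methyl-2H-pyran-2-one | Cc1cc(O)cc(=O)o1 | starting material
2 | 3-diazo-6-methyl-2H-pyran-2,4(3H)-dione | CC1=CC(=O)C(=[N+]=[N-])C(=O)O1 | intermediate
3 | 4-hydroxy-3-methoxy-6-methyl-2H-pyran-2-one | Cc1cc(O)c(OC)c(=O)o1 | intermediate
4 | 3,4-dimethoxy-6-methyl-2H-pyran-2-one | Cc1cc(OC)c(OC)c(=O)o1 | intermediate
5 | (2E)-3-(3,4-dimethoxyphenyl)prop-2-enoic acid | COc1ccc(/C=C/C(=O)O)cc1OC | starting material
6 | (2E)-3-(3,4-dimethoxyphenyl)-1-(1H-imidazol-1-yl)prop-2-en-1-one | COc1ccc(/C=C/C(=O)n2ccnc2)cc1OC | intermediate (not isolated)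
7 | (2E)-3-(3,4-dimethoxyphenyl)-N-methoxy-N-methylprop-2-enamide | COc1ccc(/C=C/C(=O)N(C)OC)cc1OC | intermediate
8 | [(3,4-dimethoxy-2-oxo-2H-pyran-6-yl)methyl]lithium | [Li]Cc1cc(OC)c(OC)c(=O)o1 | intermediate (not isolated)
9 | lithium (3E)-1-(3,4-dimethoxy-2-oxo-2H-pyran-6-yl)-4-(3,4-dimethoxyphenyl)-2-[methoxy(methyl)amino]but-3-en-2-olate (racemic) | COc1ccc(/C=C/C(O[Li])(Cc2cc(OC)c(OC)c(=O)o2)N(C)OC)cc1OC | intermediate (not isolated)
10 | 6-[(3E)-4-(3,4-dimethoxyphenyl)-2-oxobut-3-en-1-yl]-3,4-dimethoxy-2H-pyran-2-one | COc1ccc(/C=C/C(=O)Cc2cc(OC)c(OC)c(=O)o2)cc1OC | intermediate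
11 | methyl (2Z,8E)-9-(3,4-dimethoxyphenyl)-2,3-dimethoxy-5,7-dioxonona-2,8-dienoate | COC(=O)/C(OC)=C(OC)\CC(=O)CC(=O)/C=C/c1ccc(OC)c(OC)c1 | intermediate (not isolated)
12 | (2E)-1-(2,6-dihydroxy-3,4-dimethoxyphenyl)-3-(3,4-dimethoxyphenyl)prop-2-en-1-one | COc1ccc(/C=C/C(=O)c2c(O)cc(OC)c(OC)c2O)cc1OC | intermediate
13 | (2E)-3-(3,4-dimethoxyphenyl)-1-(2,3,4,6-tetramethoxyphenyl)prop-2-en-1-one | COc1ccc(/C=C/C(=O)c2c(OC)cc(OC)c(OC)c2OC)cc1OC | intermediate
14 | dichloro{2-[(2E)-3-(3,4-dimethoxyphenyl)prop-2-enoyl]-3,5,6-trimethoxyphenoxy}borane | COc1ccc(/C=C/C(=O)c2c(OC)cc(OC)c(OC)c2OB(Cl)Cl)cc1OC | intermediate (not isolated)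
15 | (2E)-3-(3,4-dimethoxyphenyl)-1-(2-hydroxy-3,4,6-trimethoxyphenyl)prop-2-en-1-one | COc1ccc(/C=C/C(=O)c2c(OC)cc(OC)c(OC)c2O)cc1OC | intermediate
16 | (2S)-2-(3,4-dimethoxyphenyl)-5,7,8-trimethoxy-2,3-dihydro-4H-chromen-4-one | COc1ccc([C@@H]2CC(=O)c3c(OC)cc(OC)c(OC)c3O2)cc1OC | target

## Step count and least certain steps

Total: 9 steps. Longest linear sequence: 8 steps (steps 1–3 and 5–9, from 1); step 4 is the side branch.

**Step 6 (key step).** The styryl ketone may be consumed by conjugate addition of methoxide or by O-attack of the diketone enol on the β-carbon. The opened chain may also simply reclose to a pyrone, or the product may cyclise further during work-up. The fallback takes the styryl unit out of the ring transformation. It sets out from 4: lithiation and acylation with N-methoxy-N-methylacetamide should give 3,4-dimethoxy-6-(2-oxopropyl)-2H-pyran-2-one F1. The same Mg(OMe)2 treatment should give 1-(2,6-dihydroxy-3,4-dimethoxyphenyl)ethan-1-one F2, and methylation (MeI, K2CO3, DMF) should give 1-(2,3,4,6-tetramethoxyphenyl)ethan-1-one F3. Claisen–Schmidt condensation of F3 with 3,4-dimethoxybenzaldehyde (KOH, EtOH) rejoins the route at 13.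

**Step 9.** Facial selectivity may be poor because the unactivated enone offers the thiourea a single binding point, and reversible ring opening under the basic catalyst may erode the enantiomeric purity or leave conversion incomplete. The fallback sets out from 15. Closure with NaOAc in refluxing EtOH should give racemic 2-(3,4-dimethoxyphenyl)-5,7,8-trimethoxy-2,3-dihydro-4H-chromen-4-one F4. Kinetic resolution by Noyori-type transfer hydrogenation follows (RuCl(p-cymene)(TsDPEN) in the enantiomeric form that reduces the (2R)-ketone faster, HCO2H/Et3N). It leaves 16 and converts the unwanted enantiomer into (2R,4R)-2-(3,4-dimethoxyphenyl)-5,7,8-trimethoxy-3,4-dihydro-2H-chromen-4-ol F5, which is separated. The fallback returns to the route at 16, at the cost of half the material per pass.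

**Step 8.** Cleavage may occur in part at the less hindered 6'-methoxy group, a second ortho ether may be lost, or the Lewis acid may close the liberated phenol onto the enone. The fallback replaces chelation-controlled dealkylation by sterically controlled alkylation. It sets out from 12, which is methylated once with one equivalent of MeI and Li2CO3 in DMF at rt; the less hindered 6'-hydroxyl should react first. It returns to the route at 15 and makes no new compound (F0).

**Step 5.** The soft extended enolate may add in the conjugate sense to the cinnamoyl amide, may react sluggishly at −78 °C, or may self-condense on warming. The fallback uses an aldehyde, to which such anions add reliably in the 1,2 sense. It sets out from 4: the lithiated pyrone is added to (2E)-3-(3,4-dimethoxyphenyl)prop-2-enal to give racemic 6-[(3E)-4-(3,4-dimethoxyphenyl)-2-hydroxybut-3-en-1-yl]-3,4-dimethoxy-2H-pyran-2-one F6. Oxidation of the allylic alcohol with Dess–Martin periodinane returns to the route at 10.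

## Further compounds

F1 | step 6 | 3,4-dimethoxy-6-(2-oxopropyl)-2H-pyran-2-one | CC(=O)Cc1cc(OC)c(OC)c(=O)o1
F2 | step 6 | 1-(2,6-dihydroxy-3,4-dimethoxyphenyl)ethan-1-one | CC(=O)c1c(O)cc(OC)c(OC)c1O
F3 | step 6 | 1-(2,3,4,6-tetramethoxyphenyl)ethan-1-one | CC(=O)c1c(OC)cc(OC)c(OC)c1OC
F4 | step 9 | racemic 2-(3,4-dimethoxyphenyl)-5,7,8-trimethoxy-2,3-dihydro-4H-chromen-4-one | COc1ccc(C2CC(=O)c3c(OC)cc(OC)c(OC)c3O2)cc1OC
F5 | step 9 | (2R,4R)-2-(3,4-dimethoxyphenyl)-5,7,8-trimethoxy-3,4-dihydro-2H-chromen-4-ol | COc1ccc([C@H]2C[C@@H](O)c3c(OC)cc(OC)c(OC)c3O2)cc1OC
F0 | step 8 | none | none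
F6 | step 5 | 6-[(3E)-4-(3,4-dimethoxyphenyl)-2-hydroxybut-3-en-1-yl]-3,4-dimethoxy-2H-pyran-2-one (racemic) | COc1ccc(/C=C/C(O)Cc2cc(OC)c(OC)c(=O)o2)cc1OC
A1 | alternative 1 | (2S)-2-(3,4-dimethoxyphenyl)-5,7-dimethoxychroman-8-ol | COc1ccc([C@@H]2CCc3c(OC)cc(OC)c(O)c3O2)cc1OC
A2 | alternative 1 | pentacarbonyl{[(2S)-2-(3,4-dimethoxyphenyl)-3,4-dihydro-2H-pyran-5-yl](methoxy)methylidene}chromium | COc1ccc([C@@H]2CCC(C(OC)=[Cr](=C=O)(=C=O)(=C=O)(=C=O)=C=O)=CO2)cc1OC
A3 | alternative 1 | methoxyacetylene (methoxyethyne) | COC#C
A4 | alternative 2 | 2-(3,4-dimethoxyphenyl)-5,7,8-trimethoxy-4H-chromen-4-one | COc1ccc(-c2cc(=O)c3c(OC)cc(OC)c(OC)c3o2)cc1OC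
A5 | alternative 2 | 6-iodo-2,3,5-trimethoxyphenol | COc1cc(OC)c(I)c(O)c1OC
A6 | alternative 2 | 4-ethynyl-1,2-dimethoxybenzene | C#Cc1ccc(OC)c(OC)c1
A7 | alternative 3 | (2S,4S)-4-(tert-butyldimethylsilyloxy)-2-(3,4-dimethoxyphenyl)-7-methoxychromane-5,8-diol | COc1ccc([C@@H]2C[C@H](O[Si](C)(C)C(C)(C)C)c3c(O)cc(OC)c(O)c3O2)cc1OC
A8 | alternative 3 | 4-[(2S,4S)-4-(tert-butyldimethylsilyloxy)-2-(3,4-dimethoxyphenyl)-3,4-dihydro-2H-pyran-6-yl]-4-hydroxy-3-methoxycyclobut-2-en-1-one (mixture of epimers at the carbinol carbon) | COc1ccc([C@@H]2C[C@H](O[Si](C)(C)C(C)(C)C)C=C(C3(O)C(OC)=CC3=O)O2)cc1OC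
A9 | alternative 3 | 3-methoxycyclobut-3-ene-1,2-dione | COC1=CC(=O)C1=O
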